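Ring A is a phloroglucinol whose three oxygens are all different (C5–OMe, C7–OH, C8a–O1), with the alkylated carbon C6 lying between C5 and C7. The route disconnects this ring at C6–C7, C7–C8 and C4a–C5: a thermal vinylketene–alkyne benzannulation joins a 3-(methoxymethoxy)cyclobutenone to a 1-methoxyalkyne that already carries the complete (S)-configured side chain, and delivers ring A with all three oxygens differentiated in one operation. The cyclobutenone oxygen is a methoxymethyl ether, so that the future O1 later directs lithiation to C4a, where the cinnamoyl unit enters; enantioselective oxa-Michael closure of ring C and one global desilylation finish the synthesis.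

Key step: step 8

The thiourea of step 14 is defined as the pseudoenantiomer, quinine- or quinidine-derived, that delivers the (2S) configuration.

Step 1
Reactants: 1 5-methylhex-4-enoic acid; 2 (R)-4-benzyloxazolidin-2-one
Product: 4 (R)-4-benzyl-3-(5-methylhex-4-enoyl)oxazolidin-2-one, via mixed anhydride 3 (not isolated)
Conditions: t-BuCOCl, Et3N, THF, –20 °C; then 2, LiCl, –20 °C → rt
Reagents that add atoms: none
Why: Activation of the acid as its mixed pivalic anhydride and LiCl-assisted N-acylation is the standard way of loading an Evans oxazolidinone auxiliary, and no stereocentre is formed.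

Step 2
Reactants: 4 (R)-4-benzyl-3-(5-methylhex-4-enoyl)oxazolidin-2-one
Product: 6 (R)-4-benzyl-3-[(2S)-2-(hydroxymethyl)-5-methylhex-4-enoyl]oxazolidin-2-one, via titanium enolate 5 (not isolated)
Conditions: TiCl4, i-Pr2NEt, CH2Cl2, 0 °C; then 1,3,5-trioxane, TiCl4, 0 °C; NH4Cl (aq)
Reagents that add atoms: 1,3,5-trioxane, C1OCOCO1
Why: Auxiliary-controlled hydroxymethylation (formaldehyde aldol of an Evans titanium enolate), in which the chelated (Z)-enolate is attacked by TiCl4-activated formaldehyde on the face remote from the benzyl group, which sets the (S) centre of the side chain.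

Step 3
Reactants: 6 (R)-4-benzyl-3-[(2S)-2-(hydroxymethyl)-5-methylhex-4-enoyl]oxazolidin-2-one
Product: 7 methyl (2S)-2-(hydroxymethyl)-5-methylhex-4-enoate
Conditions: MeOMgBr (from MeMgBr and MeOH), MeOH/CH2Cl2, 0 °C
Reagents that add atoms: methanol, CO
Why: Methanolysis of a β-hydroxy imide with bromomagnesium methoxide is a mild transesterification that attacks the exocyclic carbonyl, releases the auxiliary and should cause neither epimerisation nor retro-aldol loss of formaldehyde.

Step 4
Reactants: 7 methyl (2S)-2-(hydroxymethyl)-5-methylhex-4-enoate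
Product: 8 (3S)-3-(hydroxymethyl)-2,6-dimethylhept-5-en-2-ol
Conditions: MeMgBr (4 equiv), THF, –20 → 0 °C; NH4Cl (aq)
Reagents that add atoms: methylmagnesium bromide, C[Mg]Br
Why: Double Grignard addition to the ester (after deprotonation of the hydroxyl) gives the tertiary carbinol, and because addition outpaces enolisation at low temperature the adjacent centre should be retained.

Step 5
Reactants: 8 (3S)-3-(hydroxymethyl)-2,6-dimethylhept-5-en-2-ol
Product: 10 (2S)-5-methyl-2-[2-(triethylsilyloxy)propan-2-yl]hex-4-en-1-yl trifluoromethanesulfonate, via hydroxy triflate 9 (not isolated)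
Conditions: Tf2O, 2,6-lutidine, CH2Cl2, –78 °C; then Et3SiOTf, –78 → –30 °C; used at once
Reagents that add atoms: trifluoromethanesulfonic anhydride, O=S(=O)(OS(=O)(=O)C(F)(F)F)C(F)(F)F; triethylsilyl trifluoromethanesulfonate, CC[Si](CC)(CC)OS(=O)(=O)C(F)(F)F
Why: One-pot differentiation of a 1,3-diol, in which triflic anhydride reacts only with the primary hydroxyl at –78 °C and the remaining tertiary hydroxyl is then capped by the silyl triflate, so that the alkylating agent carries no free nucleophile.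

Step 6
Reactants: 10 (2S)-5-methyl-2-[2-(triethylsilyloxy)propan-2-yl]hex-4-en-1-yl trifluoromethanesulfonate; 11 chloroacetaldehyde dimethyl acetal
Product: 13 triethyl{[(3S)-3-(3-methoxyprop-2-yn-1-yl)-2,6-dimethylhept-5-en-2-yl]oxy}silane, via lithium methoxyacetylide 12 (not isolated)
Conditions: 11, LiNEt2 (3 equiv, from Et2NH and n-BuLi), THF, 0 °C; then 10, DMPU, –78 → –20 °C
Reagents that add atoms: none
Why: Base-induced loss of HCl and methanol from the chloroacetal gives lithium methoxyacetylide, whose SN2 alkylation by a primary triflate at low temperature is a standard entry to 1-alkoxyalkynes, and the stereocentre is one carbon away from the reacting carbon and is untouched.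

Step 7
Reactants: 14 cyclobutane-1,3-dione
Product: 15 3-(methoxymethoxy)cyclobut-2-en-1-one
Conditions: MeOCH2Cl, i-Pr2NEt, CH2Cl2, 0 °C
Reagents that add atoms: chloromethyl methyl ether, COCCl
Why: The dione reacts as its enol, a vinylogous acid, and the hard electrophile MeOCH2Cl alkylates it on oxygen to give the vinylogous ester (enol ether formation).

Step 8
Reactants: 15 3-(methoxymethoxy)cyclobut-2-en-1-one; 13 triethyl{[(3S)-3-(3-methoxyprop-2-yn-1-yl)-2,6-dimethylhept-5-en-2-yl]oxy}silane
Product: 20 3-methoxy-5-(methoxymethoxy)-2-{(2S)-5-methyl-2-[2-(triethylsilyloxy)propan-2-yl]hex-4-en-1-yl}phenol, via vinylketene 16 (not isolated), via vinylcyclobutenone 17 (not isolated), via dienylketene 18 (not isolated), via cyclohexadienone 19 (not isolated)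
Conditions: 15 (2 equiv, in portions), toluene, sealed tube, 80 → 120 °C; then K2CO3, MeOH, rt (cleaves any O-acylated phenol)
Reagents that add atoms: none
Why: Danheiser benzannulation, the closest known reaction type being the union of cyclobutenone-derived vinylketenes and alkoxyalkynes to give resorcinol monoethers. Thermal four-electron ring opening of 15 gives vinylketene 16, which adds [2+2] to the electron-rich alkyne 13 to give cyclobutenone 17, the nucleophilic chain-bearing alkyne carbon bonding to the ketene carbonyl carbon (C6–C7) and the methoxy-bearing carbon to the ketene terminus (C5–C4a). A second four-electron opening gives dienylketene 18, and ring A is closed by thermal disrotatory six-electron electrocyclisation (C7–C8) to dienone 19, which tautomerises to phenol 20. No stereocentre is formed, and the chain centre, one carbon removed from the alkyne, is not at risk under neutral thermal conditions. The only selectivity required is the regiochemistry of the ketene–alkyne cycloaddition, which the polarisation of the ynol ether secures, so that C6 emerges between the free C7 hydroxyl and the C5 methyl ether while O1 stays masked as the MOM ether.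

Step 9
Reactants: 20 3-methoxy-5-(methoxymethoxy)-2-{(2S)-5-methyl-2-[2-(triethylsilyloxy)propan-2-yl]hex-4-en-1-yl}phenol
Product: 21 triisopropyl(3-methoxy-5-(methoxymethoxy)-2-{(2S)-5-methyl-2-[2-(triethylsilyloxy)propan-2-yl]hex-4-en-1-yl}phenoxy)silane
Conditions: i-Pr3SiCl, imidazole, DMF, rt
Reagents that add atoms: triisopropylsilyl chloride, CC(C)[Si](Cl)(C(C)C)C(C)C
Why: Silylation of the only free phenol under conditions that leave the MOM ether alone installs a bulky, non-coordinating group on O7 that will shield C8 in the lithiation.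

Step 10
Reactants: 22 2,4-dihydroxybenzaldehyde
Product: 23 2,4-bis(triisopropylsilyloxy)benzaldehyde
Conditions: i-Pr3SiCl, imidazole, DMF, rt → 40 °C
Reagents that add atoms: triisopropylsilyl chloride, CC(C)[Si](Cl)(C(C)C)C(C)C
Why: Routine silylation of both phenols, chosen so that every protecting group of the late intermediates falls in one fluoride step.

Step 11
Reactants: 23 2,4-bis(triisopropylsilyloxy)benzaldehyde
Product: 24 (E)-3-[2,4-bis(triisopropylsilyloxy)phenyl]-N-methoxy-N-methylprop-2-enamide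
Conditions: (EtO)2P(O)CH2C(O)N(OMe)Me, NaH, THF, 0 °C → rt
Reagents that add atoms: diethyl [2-(methoxy(methyl)amino)-2-oxoethyl]phosphonate, CCOP(=O)(CC(=O)N(C)OC)OCC
Why: Horner–Wadsworth–Emmons olefination with a stabilised phosphonoacetamide anion gives the (E)-configured Weinreb enamide.

Step 12
Reactants: 21 triisopropyl(3-methoxy-5-(methoxymethoxy)-2-{(2S)-5-methyl-2-[2-(triethylsilyloxy)propan-2-yl]hex-4-en-1-yl}phenoxy)silane; 24 (E)-3-[2,4-bis(triisopropylsilyloxy)phenyl]-N-methoxy-N-methylprop-2-enamide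
Product: 26 (E)-3-[2,4-bis(triisopropylsilyloxy)phenyl]-1-[2-methoxy-6-(methoxymethoxy)-3-{(2S)-5-methyl-2-[2-(triethylsilyloxy)propan-2-yl]hex-4-en-1-yl}-4-(triisopropylsilyloxy)phenyl]prop-2-en-1-one, via aryllithium 25 (not isolated)
Conditions: 21, n-BuLi, THF, 0 °C; then 24, –78 → –20 °C; NH4Cl (aq)
Reagents that add atoms: none
Why: Directed ortho-metalation followed by Weinreb ketone synthesis, in which the MOM ether and the methoxy group together direct n-BuLi to C4a while the silyloxy group shields C8, and the aryllithium adds once to the amide carbonyl, which releases the (E)-enone only on aqueous quench.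

Step 13
Reactants: 26 (the MOM-protected chalcone of step 12)
Product: 27 (E)-3-[2,4-bis(triisopropylsilyloxy)phenyl]-1-[6-hydroxy-2-methoxy-3-{(2S)-5-methyl-2-[2-(triethylsilyloxy)propan-2-yl]hex-4-en-1-yl}-4-(triisopropylsilyloxy)phenyl]prop-2-en-1-one
Conditions: MgBr2·OEt2 (3 equiv), Et2O/CH2Cl2, 0 °C → rt; aqueous work-up
Reagents that add atoms: none
Why: Chelation of MgBr2 between the ketone oxygen and the ortho acetal oxygen activates only this MOM ether towards bromide (chelation-assisted Lewis acid deprotection), which should spare the silyl ethers, the enone and the trisubstituted alkene.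

Step 14
Reactants: 27 (the 2'-hydroxychalcone of step 13)
Product: 28 (2S)-2-[2,4-bis(triisopropylsilyloxy)phenyl]-5-methoxy-6-{(2S)-5-methyl-2-[2-(triethylsilyloxy)propan-2-yl]hex-4-en-1-yl}-7-(triisopropylsilyloxy)chroman-4-one
Conditions: N-[3,5-bis(trifluoromethyl)phenyl]-N'-(9-deoxy-epi-quinin-9-yl or 9-deoxy-epi-quinidin-9-yl)thiourea (15 mol %, the pseudoenantiomer that gives the (2S) flavanone), toluene, 0 °C → rt
Reagents that add atoms: none
Why: Enantioselective 6-endo intramolecular oxa-Michael addition of a 2'-hydroxychalcone under bifunctional cinchona catalysis, in which the quinuclidine activates the phenol and the thiourea binds the enone carbonyl so that oxygen adds to the Si face of the β-carbon and sets C2 as (S), the flanking methoxy group twisting the enone and favouring closure.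

Step 15
Reactants: 28 (the silylated flavanone of step 14)
Product: 29 (2S)-2-(2,4-dihydroxyphenyl)-7-hydroxy-6-[(2S)-2-(2-hydroxypropan-2-yl)-5-methylhex-4-en-1-yl]-5-methoxychroman-4-one
Conditions: Bu4NF, AcOH (1:1), THF, 0 °C → rt
Reagents that add atoms: none
Why: Fluoride cleaves the three aryl silyl ethers and the tertiary silyl ether in one operation, and the acetic acid buffer keeps the phenols protonated so that base-induced opening of ring C (retro-oxa-Michael), which would scramble C2, is avoided.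

Compound list
1 | 5-methylhex-4-enoic acid | CC(C)=CCCC(=O)O | starting material
2 | (R)-4-benzyloxazolidin-2-one | O=C1N[C@H](Cc2ccccc2)CO1 | starting material
3 | 5-methylhex-4-enoic pivalic anhydride | CC(C)=CCCC(=O)OC(=O)C(C)(C)C | intermediate (not isolated)
4 | (R)-4-benzyl-3-(5-methylhex-4-enoyl)oxazolidin-2-one | CC(C)=CCCC(=O)N1[C@H](Cc2ccccc2)COC1=O | intermediate
5 | trichlorotitanium (Z)-enolate of 4 | CC(C)=CC/C=C(\O[Ti](Cl)(Cl)Cl)N1[C@H](Cc2ccccc2)COC1=O | intermediate (not isolated)
6 | (R)-4-benzyl-3-[(2S)-2-(hydroxymethyl)-5-methylhex-4-enoyl]oxazolidin-2-one | OC[C@H](CC=C(C)C)C(=O)N1[C@H](Cc2ccccc2)COC1=O | intermediate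
7 | methyl (2S)-2-(hydroxymethyl)-5-methylhex-4-enoate | OC[C@H](CC=C(C)C)C(=O)OC | intermediate
8 | (3S)-3-(hydroxymethyl)-2,6-dimethylhept-5-en-2-ol | OC[C@H](CC=C(C)C)C(C)(C)O | intermediate
9 | (2S)-2-(2-hydroxypropan-2-yl)-5-methylhex-4-en-1-yl trifluoromethanesulfonate | FC(F)(F)S(=O)(=O)OC[C@H](CC=C(C)C)C(C)(C)O | intermediate (not isolated)
10 | (2S)-5-methyl-2-[2-(triethylsilyloxy)propan-2-yl]hex-4-en-1-yl trifluoromethanesulfonate | FC(F)(F)S(=O)(=O)OC[C@H](CC=C(C)C)C(C)(C)O[Si](CC)(CC)CC | intermediate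
11 | chloroacetaldehyde dimethyl acetal (2-chloro-1,1-dimethoxyethane) | COC(CCl)OC | starting material
12 | lithium methoxyacetylide | [Li]C#COC | intermediate (not isolated)
13 | triethyl{[(3S)-3-(3-methoxyprop-2-yn-1-yl)-2,6-dimethylhept-5-en-2-yl]oxy}silane | COC#CC[C@H](CC=C(C)C)C(C)(C)O[Si](CC)(CC)CC | intermediate
14 | cyclobutane-1,3-dione | O=C1CC(=O)C1 | starting material
15 | 3-(methoxymethoxy)cyclobut-2-en-1-one | COCOC1=CC(=O)C1 | intermediate
16 | 3-(methoxymethoxy)buta-1,3-dien-1-one, the [1-(methoxymethoxy)ethenyl]ketene | C=C(OCOC)C=C=O | intermediate (not isolated)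
17 | 3-methoxy-4-[1-(methoxymethoxy)ethenyl]-2-{(2S)-5-methyl-2-[2-(triethylsilyloxy)propan-2-yl]hex-4-en-1-yl}cyclobut-2-en-1-one (both configurations at C4) | COCOC(=C)C1C(OC)=C(C[C@H](CC=C(C)C)C(C)(C)O[Si](CC)(CC)CC)C1=O | intermediate (not isolated)
18 | 3-methoxy-5-(methoxymethoxy)-2-{(2S)-5-methyl-2-[2-(triethylsilyloxy)propan-2-yl]hex-4-en-1-yl}hexa-1,3,5-trien-1-one (C2 and C5 cis on the central double bond) | O=C=C(C[C@H](CC=C(C)C)C(C)(C)O[Si](CC)(CC)CC)/C(OC)=C\C(=C)OCOC | intermediate (not isolated)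
19 | 3-methoxy-5-(methoxymethoxy)-2-{(2S)-5-methyl-2-[2-(triethylsilyloxy)propan-2-yl]hex-4-en-1-yl}cyclohexa-2,4-dien-1-one | O=C1CC(OCOC)=CC(OC)=C1C[C@H](CC=C(C)C)C(C)(C)O[Si](CC)(CC)CC | intermediate (not isolated)
20 | 3-methoxy-5-(methoxymethoxy)-2-{(2S)-5-methyl-2-[2-(triethylsilyloxy)propan-2-yl]hex-4-en-1-yl}phenol | COc1cc(OCOC)cc(O)c1C[C@H](CC=C(C)C)C(C)(C)O[Si](CC)(CC)CC | intermediate
21 | triisopropyl(3-methoxy-5-(methoxymethoxy)-2-{(2S)-5-methyl-2-[2-(triethylsilyloxy)propan-2-yl]hex-4-en-1-yl}phenoxy)silane | COc1cc(OCOC)cc(O[Si](C(C)C)(C(C)C)C(C)C)c1C[C@H](CC=C(C)C)C(C)(C)O[Si](CC)(CC)CC | intermediate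
22 | 2,4-dihydroxybenzaldehyde | O=Cc1ccc(O)cc1O | starting material
23 | 2,4-bis(triisopropylsilyloxy)benzaldehyde | O=Cc1ccc(O[Si](C(C)C)(C(C)C)C(C)C)cc1O[Si](C(C)C)(C(C)C)C(C)C | intermediate
24 | (E)-3-[2,4-bis(triisopropylsilyloxy)phenyl]-N-methoxy-N-methylprop-2-enamide | CON(C)C(=O)/C=C/c1ccc(O[Si](C(C)C)(C(C)C)C(C)C)cc1O[Si](C(C)C)(C(C)C)C(C)C | intermediate
25 | aryllithium of 21, lithiated between the methoxy and methoxymethoxy groups (C4a) | COc1c([Li])c(OCOC)cc(O[Si](C(C)C)(C(C)C)C(C)C)c1C[C@H](CC=C(C)C)C(C)(C)O[Si](CC)(CC)CC | intermediate (not isolated)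
26 | (E)-3-[2,4-bis(triisopropylsilyloxy)phenyl]-1-[2-methoxy-6-(methoxymethoxy)-3-{(2S)-5-methyl-2-[2-(triethylsilyloxy)propan-2-yl]hex-4-en-1-yl}-4-(triisopropylsilyloxy)phenyl]prop-2-en-1-one | COc1c(C(=O)/C=C/c2ccc(O[Si](C(C)C)(C(C)C)C(C)C)cc2O[Si](C(C)C)(C(C)C)C(C)C)c(OCOC)cc(O[Si](C(C)C)(C(C)C)C(C)C)c1C[C@H](CC=C(C)C)C(C)(C)O[Si](CC)(CC)CC | intermediate
27 | (E)-3-[2,4-bis(triisopropylsilyloxy)phenyl]-1-[6-hydroxy-2-methoxy-3-{(2S)-5-methyl-2-[2-(triethylsilyloxy)propan-2-yl]hex-4-en-1-yl}-4-(triisopropylsilyloxy)phenyl]prop-2-en-1-one | COc1c(C(=O)/C=C/c2ccc(O[Si](C(C)C)(C(C)C)C(C)C)cc2O[Si](C(C)C)(C(C)C)C(C)C)c(O)cc(O[Si](C(C)C)(C(C)C)C(C)C)c1C[C@H](CC=C(C)C)C(C)(C)O[Si](CC)(CC)CC | intermediate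
28 | (2S)-2-[2,4-bis(triisopropylsilyloxy)phenyl]-5-methoxy-6-{(2S)-5-methyl-2-[2-(triethylsilyloxy)propan-2-yl]hex-4-en-1-yl}-7-(triisopropylsilyloxy)chroman-4-one | COc1c(C[C@H](CC=C(C)C)C(C)(C)O[Si](CC)(CC)CC)c(O[Si](C(C)C)(C(C)C)C(C)C)cc2c1C(=O)C[C@@H](c1ccc(O[Si](C(C)C)(C(C)C)C(C)C)cc1O[Si](C(C)C)(C(C)C)C(C)C)O2 | intermediate
29 | (2S)-2-(2,4-dihydroxyphenyl)-7-hydroxy-6-[(2S)-2-(2-hydroxypropan-2-yl)-5-methylhex-4-en-1-yl]-5-methoxychroman-4-one | COc1c(C[C@H](CC=C(C)C)C(C)(C)O)c(O)cc2c1C(=O)C[C@@H](c1ccc(O)cc1O)O2 | target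

Total step count: 15. Longest linear sequence: 12 steps (steps 1–6, 8, 9 and 12–15).

The three steps most likely to fail

Step 8 (benzannulation). The cyclobutenone is a vinylogous ester and may open too slowly, or the oxygenated vinylketene may oligomerise or acylate the product phenol faster than the alkyne captures it. Fallback: ring A is taken ready-made and the chain centre is set by auxiliary-controlled benzylation instead. Commercial 2,4-dihydroxy-6-methoxybenzaldehyde F1 is etherified at the non-chelated para hydroxyl (MeOCH2Cl, i-Pr2NEt) to 2-hydroxy-6-methoxy-4-(methoxymethoxy)benzaldehyde F2. Silylation (i-Pr3SiCl, imidazole) then gives 2-methoxy-4-(methoxymethoxy)-6-(triisopropylsilyloxy)benzaldehyde F3, NaBH4 reduction gives the benzyl alcohol F4, and CBr4/PPh3 gives the benzyl bromide F5, which is used crude. The route is left at imide 4: its enolate (NaN(SiMe3)2, THF, –78 °C) is alkylated by F5 on the face remote from the benzyl group, the same facial sense as in step 2, which should give the benzylated imide F6 with the (S) chain centre. Methanolysis with bromomagnesium methoxide gives the methyl ester F7, MeMgBr gives the tertiary alcohol F8, and Et3SiOTf/2,6-lutidine at –78 °C rejoins the route at 21.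

Step 14 (asymmetric oxa-Michael closure). Facial discrimination may be poor, because the phenol is strongly hydrogen-bonded and the ortho-silyloxy B ring is bulky, and an uncatalysed racemic closure may compete. Fallback: 27 is closed without stereocontrol (catalytic DBU, CH2Cl2, rt), which should give 28 together with its C2 epimer, (2R)-2-[2,4-bis(triisopropylsilyloxy)phenyl]-5-methoxy-6-{(2S)-5-methyl-2-[2-(triethylsilyloxy)propan-2-yl]hex-4-en-1-yl}-7-(triisopropylsilyloxy)chroman-4-one F9. Because the chain centre is fixed the two are diastereomers and can be separated by preparative HPLC. F9 is returned to the same basic conditions, where it reopens to 27 and recloses, so the material is funnelled to 28, where the route is rejoined.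

Step 6 (acetylide alkylation). The basic acetylide may cause E2 elimination of the β-branched triflate, and the liberated diethylamine may be N-alkylated. Fallback: displacement at a sulfonate is replaced by opening of a strained ether, which has no elimination pathway. Diol 8 is tosylated at the primary hydroxyl (TsCl, pyridine) to (2S)-2-(2-hydroxypropan-2-yl)-5-methylhex-4-en-1-yl 4-methylbenzenesulfonate F10 and closed with NaH in THF to (3S)-2,2-dimethyl-3-(3-methylbut-2-en-1-yl)oxetane F11. Lithium methoxyacetylide 12 with BF3·OEt2 (THF, –78 °C) opens the oxetane at its CH2 carbon to give (3S)-3-(3-methoxyprop-2-yn-1-yl)-2,6-dimethylhept-5-en-2-ol F12. Silylation (Et3SiCl, imidazole, DMAP, DMF) rejoins the route at 13.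

Further compounds
F1 | step 8 | 2,4-dihydroxy-6-methoxybenzaldehyde (purchased) | O=Cc1c(O)cc(O)cc1OC
F2 | step 8 | 2-hydroxy-6-methoxy-4-(methoxymethoxy)benzaldehyde | O=Cc1c(O)cc(OCOC)cc1OC
F3 | step 8 | 2-methoxy-4-(methoxymethoxy)-6-(triisopropylsilyloxy)benzaldehyde | O=Cc1c(O[Si](C(C)C)(C(C)C)C(C)C)cc(OCOC)cc1OC
F4 | step 8 | [2-methoxy-4-(methoxymethoxy)-6-(triisopropylsilyloxy)phenyl]methanol | OCc1c(O[Si](C(C)C)(C(C)C)C(C)C)cc(OCOC)cc1OC
F5 | step 8 | [2-(bromomethyl)-3-methoxy-5-(methoxymethoxy)phenoxy]triisopropylsilane | BrCc1c(O[Si](C(C)C)(C(C)C)C(C)C)cc(OCOC)cc1OC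
F6 | step 8 | (R)-4-benzyl-3-[(2S)-2-{[2-methoxy-4-(methoxymethoxy)-6-(triisopropylsilyloxy)phenyl]methyl}-5-methylhex-4-enoyl]oxazolidin-2-one | COc1cc(OCOC)cc(O[Si](C(C)C)(C(C)C)C(C)C)c1C[C@H](CC=C(C)C)C(=O)N1[C@H](Cc2ccccc2)COC1=O
F7 | step 8 | methyl (2S)-2-{[2-methoxy-4-(methoxymethoxy)-6-(triisopropylsilyloxy)phenyl]methyl}-5-methylhex-4-enoate | COc1cc(OCOC)cc(O[Si](C(C)C)(C(C)C)C(C)C)c1C[C@H](CC=C(C)C)C(=O)OC
F8 | step 8 | (3S)-3-{[2-methoxy-4-(methoxymethoxy)-6-(triisopropylsilyloxy)phenyl]methyl}-2,6-dimethylhept-5-en-2-ol | COc1cc(OCOC)cc(O[Si](C(C)C)(C(C)C)C(C)C)c1C[C@H](CC=C(C)C)C(C)(C)O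
F9 | step 14 | (2R)-2-[2,4-bis(triisopropylsilyloxy)phenyl]-5-methoxy-6-{(2S)-5-methyl-2-[2-(triethylsilyloxy)propan-2-yl]hex-4-en-1-yl}-7-(triisopropylsilyloxy)chroman-4-one | COc1c(C[C@H](CC=C(C)C)C(C)(C)O[Si](CC)(CC)CC)c(O[Si](C(C)C)(C(C)C)C(C)C)cc2c1C(=O)C[C@H](c1ccc(O[Si](C(C)C)(C(C)C)C(C)C)cc1O[Si](C(C)C)(C(C)C)C(C)C)O2
F10 | step 6 | (2S)-2-(2-hydroxypropan-2-yl)-5-methylhex-4-en-1-yl 4-methylbenzenesulfonate | Cc1ccc(cc1)S(=O)(=O)OC[C@H](CC=C(C)C)C(C)(C)O
F11 | step 6 | (3S)-2,2-dimethyl-3-(3-methylbut-2-en-1-yl)oxetane | CC(C)=CC[C@H]1COC1(C)C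
F12 | step 6 | (3S)-3-(3-methoxyprop-2-yn-1-yl)-2,6-dimethylhept-5-en-2-ol | COC#CC[C@H](CC=C(C)C)C(C)(C)O
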